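**Retrosynthetic overview**

- Ring labels: ring A is the sulfated 3,5-dibromophenyl ring, ring B the central tribromo ring (C1 bears the oxygen to ring A, C2 the oxygen to ring C), ring C the 2,4-dibromophenyl ring.
- The plan rests on the pattern of ring B: Br at C3 and C5 lie ortho and para to the C2 oxygen, Br at C4 lies para to the C1 oxygen, and C6–H is the one site neither oxygen favours. A ring B with a free C2–OH and the C1 aryl ether should therefore take up exactly these three bromines.
- Disconnections, from the end: the ArO–SO3H bond; the bond from the ring B C2 oxygen to ring C (aryl transfer from a diaryliodonium salt); the three C–Br bonds of ring B (one-flask tribromination); the bond from the ring B C1 oxygen to ring A (SNAr of guaiacol on a 2-fluorobenzaldehyde, the formyl group then becoming the ring A oxygen by Baeyer–Villiger oxidation).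
- No ring is formed. The three benzene rings come from commercial arenes and are joined A–B first, then B–C.

Key step: step 5

Assumption: the target is taken as the free aryl hydrogen sulfate as drawn; it is liberated cold from its pyridinium salt and would in practice be stored as a salt.

**Route**

Step 1
Reactants: 1 guaiacol (2-methoxyphenol); 2 3,5-dibromo-2-fluorobenzaldehyde
Product: 3 3,5-dibromo-2-(2-methoxyphenoxy)benzaldehyde
Conditions: K2CO3, DMF, 70 °C
Reagents that add atoms: none
Why: Nucleophilic aromatic substitution by addition–elimination: the fluoride is ortho to the formyl group and should be displaced by the phenoxide through a Meisenheimer intermediate, while both bromines are meta to the formyl group and are not activated.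

Step 2
Reactants: 3 3,5-dibromo-2-(2-methoxyphenoxy)benzaldehyde
Product: 5 3,5-dibromo-2-(2-methoxyphenoxy)phenol, via aryl formate 4 (not isolated)
Conditions: mCPBA, CH2Cl2, 40 °C; aq. NaHCO3 wash; then Et3N (cat.), MeOH, rt
Reagents that add atoms: mCPBA, O=C(OO)c1cccc(Cl)c1
Why: Baeyer–Villiger (Dakin-type) oxidation: in the Criegee adduct the aryl group, supported by its ortho aryloxy donor, should migrate in preference to hydride, and the labile aryl formate is then methanolysed under mild base catalysis.

Step 3
Reactants: 5 3,5-dibromo-2-(2-methoxyphenoxy)phenol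
Product: 6 3,5-dibromo-2-(2-methoxyphenoxy)phenyl methanesulfonate
Conditions: MsCl, Et3N, CH2Cl2, 0 °C
Reagents that add atoms: methanesulfonyl chloride, CS(=O)(=O)Cl
Why: O-Sulfonylation of a phenol; the mesyloxy group is chosen because it should withstand BBr3 and bromine, deactivates ring A, and is later removed by hydroxide.

Step 4
Reactants: 6 3,5-dibromo-2-(2-methoxyphenoxy)phenyl methanesulfonate
Product: 7 3,5-dibromo-2-(2-hydroxyphenoxy)phenyl methanesulfonate
Conditions: BBr3, CH2Cl2, −78 °C → 0 °C; then H2O
Reagents that add atoms: none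
Why: Lewis-acid demethylation of an aryl methyl ether: BBr3 binds the methoxy oxygen and bromide attacks the methyl carbon by SN2, whereas the diaryl ether and the aryl mesylate offer no alkyl C–O bond and should stay intact.

Step 5
Reactants: 7 3,5-dibromo-2-(2-hydroxyphenoxy)phenyl methanesulfonate
Product: 8 3,5-dibromo-2-(3,4,5-tribromo-2-hydroxyphenoxy)phenyl methanesulfonate
Conditions: Br2 (3.05 equiv), AcOH, 20 °C → 45 °C
Reagents that add atoms: bromine, BrBr
Why: Each bromine enters by electrophilic aromatic substitution through an oxygen-stabilised arenium ion, the classical bromination of a phenol in acetic acid. The free C2 hydroxyl makes ring B far more reactive than ring A and should send the first two bromines to C5 (para) and C3 (ortho). The two sites then left, C4 and C6, are both meta to the hydroxyl, so the C1 ether oxygen decides; its para position C4 should be preferred over the ortho position C6, which lies under the twisted, 2,6-disubstituted ring A, the closest analogy being the tribromination of guaiacol to 4,5,6-tribromoguaiacol, which leaves the site ortho to the ether free. No ring is closed and no stereocentre is formed. Ring A should stay untouched because its two open positions are meta to its ether oxygen and it carries two bromines and the electron-withdrawing mesyloxy group. A fourth bromination at C6 is held back by the three deactivating bromines and by charging only three equivalents of bromine.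

Step 6
Reactants: 9 2,4-dibromo-1-iodobenzene; 10 1,3,5-trimethoxybenzene
Product: 12 (2,4-dibromophenyl)(2,4,6-trimethoxyphenyl)iodonium 4-methylbenzenesulfonate, via hydroxy(tosyloxy)iodoarene 11 (not isolated)
Conditions: mCPBA, TsOH·H2O, MeCN, 77 °C; then 10, 77 °C → rt
Reagents that add atoms: p-toluenesulfonic acid monohydrate, Cc1ccc(cc1)S(=O)(=O)O.O (tosyloxy ligand of 11 and tosylate of 12); mCPBA, O=C(OO)c1cccc(Cl)c1 (oxygen of the hydroxy ligand of 11 only, lost as water on forming 12)
Why: One-pot diaryliodonium synthesis: the peracid oxidises the aryl iodide to a trivalent iodine hydroxy(tosyloxy) species (Koser-type reagent), which then substitutes the electron-rich trimethoxybenzene by electrophilic aromatic substitution.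

Step 7
Reactants: 8 3,5-dibromo-2-(3,4,5-tribromo-2-hydroxyphenoxy)phenyl methanesulfonate; 12 (2,4-dibromophenyl)(2,4,6-trimethoxyphenyl)iodonium 4-methylbenzenesulfonate
Product: 13 3,5-dibromo-2-[3,4,5-tribromo-2-(2,4-dibromophenoxy)phenoxy]phenyl methanesulfonate
Conditions: K2CO3, MeCN, 55 °C
Reagents that add atoms: none
Why: Metal-free O-arylation of a phenol with a diaryliodonium salt: the phenoxide replaces tosylate on trivalent iodine and ligand coupling should deliver the electron-poorer, ortho-substituted 2,4-dibromophenyl group while the trimethoxyphenyl group leaves as its aryl iodide; carbonate suffices for the acidic tribromophenol and should spare the mesylate.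

Step 8
Reactants: 13 3,5-dibromo-2-[3,4,5-tribromo-2-(2,4-dibromophenoxy)phenoxy]phenyl methanesulfonate
Product: 14 3,5-dibromo-2-[3,4,5-tribromo-2-(2,4-dibromophenoxy)phenoxy]phenol
Conditions: NaOH, THF/MeOH/H2O, 50 °C; then aq. HCl
Reagents that add atoms: none
Why: Alkaline hydrolysis of an aryl sulfonate ester: hydroxide attacks sulfur and expels the stabilised dibromophenoxide, while the diaryl ether bonds and the unactivated aryl bromides should be inert to hydroxide at this temperature.

Step 9
Reactants: 14 3,5-dibromo-2-[3,4,5-tribromo-2-(2,4-dibromophenoxy)phenoxy]phenol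
Product: 16 bromoiesol A sulfate (3,5-dibromo-2-[3,4,5-tribromo-2-(2,4-dibromophenoxy)phenoxy]phenyl hydrogen sulfate), via pyridinium aryl sulfate 15 (not isolated)
Conditions: SO3·pyridine, pyridine, 50 °C; then cation-exchange resin (H+ form), MeOH, 0 °C
Reagents that add atoms: sulfur trioxide pyridine complex, O=S(=O)=O.c1ccncc1
Why: O-Sulfation of a phenol by transfer of sulfur trioxide from its pyridine complex should give the pyridinium aryl sulfate, from which the cold acidic resin takes up pyridinium and leaves the free hydrogen sulfate.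

**Compound list**

1 | guaiacol (2-methoxyphenol) | COc1ccccc1O | starting material
2 | 3,5-dibromo-2-fluorobenzaldehyde | O=Cc1cc(Br)cc(Br)c1F | starting material
3 | 3,5-dibromo-2-(2-methoxyphenoxy)benzaldehyde | COc1ccccc1Oc1c(Br)cc(Br)cc1C=O | intermediate
4 | 3,5-dibromo-2-(2-methoxyphenoxy)phenyl formate | COc1ccccc1Oc1c(Br)cc(Br)cc1OC=O | intermediate
5 | 3,5-dibromo-2-(2-methoxyphenoxy)phenol | COc1ccccc1Oc1c(Br)cc(Br)cc1O | intermediate
6 | 3,5-dibromo-2-(2-methoxyphenoxy)phenyl methanesulfonate | COc1ccccc1Oc1c(Br)cc(Br)cc1OS(C)(=O)=O | intermediate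
7 | 3,5-dibromo-2-(2-hydroxyphenoxy)phenyl methanesulfonate | CS(=O)(=O)Oc1cc(Br)cc(Br)c1Oc1ccccc1O | intermediate
8 | 3,5-dibromo-2-(3,4,5-tribromo-2-hydroxyphenoxy)phenyl methanesulfonate | CS(=O)(=O)Oc1cc(Br)cc(Br)c1Oc1cc(Br)c(Br)c(Br)c1O | intermediate
9 | 2,4-dibromo-1-iodobenzene | Brc1ccc(I)c(Br)c1 | starting material
10 | 1,3,5-trimethoxybenzene | COc1cc(OC)cc(OC)c1 | starting material
11 | 2,4-dibromo-1-[hydroxy(tosyloxy)iodo]benzene | Cc1ccc(cc1)S(=O)(=O)OI(O)c1ccc(Br)cc1Br | intermediate
12 | (2,4-dibromophenyl)(2,4,6-trimethoxyphenyl)iodonium 4-methylbenzenesulfonate | COc1cc(OC)c([I+]c2ccc(Br)cc2Br)c(OC)c1.Cc1ccc(cc1)S(=O)(=O)[O-] | intermediate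
13 | 3,5-dibromo-2-[3,4,5-tribromo-2-(2,4-dibromophenoxy)phenoxy]phenyl methanesulfonate | CS(=O)(=O)Oc1cc(Br)cc(Br)c1Oc1cc(Br)c(Br)c(Br)c1Oc1ccc(Br)cc1Br | intermediate
14 | 3,5-dibromo-2-[3,4,5-tribromo-2-(2,4-dibromophenoxy)phenoxy]phenol | Oc1cc(Br)cc(Br)c1Oc1cc(Br)c(Br)c(Br)c1Oc1ccc(Br)cc1Br | intermediate
15 | pyridinium 3,5-dibromo-2-[3,4,5-tribromo-2-(2,4-dibromophenoxy)phenoxy]phenyl sulfate | [O-]S(=O)(=O)Oc1cc(Br)cc(Br)c1Oc1cc(Br)c(Br)c(Br)c1Oc1ccc(Br)cc1Br.c1cc[nH+]cc1 | intermediate
16 | bromoiesol A sulfate | O=S(=O)(O)Oc1cc(Br)cc(Br)c1Oc1cc(Br)c(Br)c(Br)c1Oc1ccc(Br)cc1Br | target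

**Step count**

Total: 9 steps. Longest linear sequence: 8 steps (1, 2, 3, 4, 5, 7, 8, 9); step 6 is a one-step branch that joins at step 7.

**Steps most likely to fail**

Step 5. The third bromination may not separate C4 from C6 cleanly, because the electron-poor ring A makes the C1 oxygen a weaker para director than a methoxy group. The reaction may also stall after two bromines or run on to a fourth. Fallback, setting out from 1 and returning at 14: the bromination is moved onto guaiacol itself, where the pattern is established.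
- Compound 1 with Br2 (3 equiv) in AcOH should give 2,3,4-tribromo-6-methoxyphenol F1 (4,5,6-tribromoguaiacol).
- Its phenol is arylated with iodonium salt 12 (K2CO3, MeCN, 55 °C) to 1,2,3-tribromo-4-(2,4-dibromophenoxy)-5-methoxybenzene F2.
- BBr3 in CH2Cl2 frees 3,4,5-tribromo-2-(2,4-dibromophenoxy)phenol F3.
- SNAr of F3 on aldehyde 2 (K2CO3, DMF, 80 °C) gives 3,5-dibromo-2-[3,4,5-tribromo-2-(2,4-dibromophenoxy)phenoxy]benzaldehyde F4.
- Baeyer–Villiger oxidation with mCPBA gives 3,5-dibromo-2-[3,4,5-tribromo-2-(2,4-dibromophenoxy)phenoxy]phenyl formate F5, which is methanolysed (Et3N, MeOH) to phenol 14.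

Step 7. Aryl transfer to the crowded, weakly nucleophilic phenoxide (flanked by the C3 bromine and the ring A aryloxy group) may be slow, leaving room for base-induced loss of the mesyl group or decomposition of the iodonium salt. Fallback, setting out from 8 and returning at 13: ring C is attached by SNAr and its second bromine is introduced afterwards.
- Compound 8 with 4-bromo-1-fluoro-2-nitrobenzene (K2CO3, DMF, 60 °C) should give 3,5-dibromo-2-[3,4,5-tribromo-2-(4-bromo-2-nitrophenoxy)phenoxy]phenyl methanesulfonate F6.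
- Fe powder and NH4Cl in EtOH/H2O reduce the nitro group to 2-[2-(2-amino-4-bromophenoxy)-3,4,5-tribromophenoxy]-3,5-dibromophenyl methanesulfonate F7.
- Sandmeyer bromination (t-BuONO, CuBr2, MeCN) converts F7 into 13.

Step 9. Sulfation of the ortho-aryloxy phenol may be incomplete, and the sulfate group may be lost by acid-promoted hydrolysis while the free acid is liberated on the resin. Fallback, setting out from 14 and returning at 16: the sulfate is carried as a neutral, chromatographable diester.
- Compound 14 with 2,2,2-trichloroethyl chlorosulfate (Et3N, DMAP, THF) should give 3,5-dibromo-2-[3,4,5-tribromo-2-(2,4-dibromophenoxy)phenoxy]phenyl 2,2,2-trichloroethyl sulfate F8.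
- Zn dust and HCO2NH4 in MeOH remove the trichloroethyl group by reductive fragmentation to give ammonium 3,5-dibromo-2-[3,4,5-tribromo-2-(2,4-dibromophenoxy)phenoxy]phenyl sulfate F9.
- Brief contact of F9 with the cold acidic resin gives 16.

**Further compounds**

F1 | step 5 | 2,3,4-tribromo-6-methoxyphenol (4,5,6-tribromoguaiacol) | COc1cc(Br)c(Br)c(Br)c1O
F2 | step 5 | 1,2,3-tribromo-4-(2,4-dibromophenoxy)-5-methoxybenzene | COc1cc(Br)c(Br)c(Br)c1Oc1ccc(Br)cc1Br
F3 | step 5 | 3,4,5-tribromo-2-(2,4-dibromophenoxy)phenol | Oc1cc(Br)c(Br)c(Br)c1Oc1ccc(Br)cc1Br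
F4 | step 5 | 3,5-dibromo-2-[3,4,5-tribromo-2-(2,4-dibromophenoxy)phenoxy]benzaldehyde | O=Cc1cc(Br)cc(Br)c1Oc1cc(Br)c(Br)c(Br)c1Oc1ccc(Br)cc1Br
F5 | step 5 | 3,5-dibromo-2-[3,4,5-tribromo-2-(2,4-dibromophenoxy)phenoxy]phenyl formate | O=COc1cc(Br)cc(Br)c1Oc1cc(Br)c(Br)c(Br)c1Oc1ccc(Br)cc1Br
F6 | step 7 | 3,5-dibromo-2-[3,4,5-tribromo-2-(4-bromo-2-nitrophenoxy)phenoxy]phenyl methanesulfonate | CS(=O)(=O)Oc1cc(Br)cc(Br)c1Oc1cc(Br)c(Br)c(Br)c1Oc1ccc(Br)cc1[N+](=O)[O-]
F7 | step 7 | 2-[2-(2-amino-4-bromophenoxy)-3,4,5-tribromophenoxy]-3,5-dibromophenyl methanesulfonate | CS(=O)(=O)Oc1cc(Br)cc(Br)c1Oc1cc(Br)c(Br)c(Br)c1Oc1ccc(Br)cc1N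
F8 | step 9 | 3,5-dibromo-2-[3,4,5-tribromo-2-(2,4-dibromophenoxy)phenoxy]phenyl 2,2,2-trichloroethyl sulfate | ClC(Cl)(Cl)COS(=O)(=O)Oc1cc(Br)cc(Br)c1Oc1cc(Br)c(Br)c(Br)c1Oc1ccc(Br)cc1Br
F9 | step 9 | ammonium 3,5-dibromo-2-[3,4,5-tribromo-2-(2,4-dibromophenoxy)phenoxy]phenyl sulfate | [NH4+].[O-]S(=O)(=O)Oc1cc(Br)cc(Br)c1Oc1cc(Br)c(Br)c(Br)c1Oc1ccc(Br)cc1Br
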